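The disconnection is the bond between C1 of the second geranyl chain and C4 of ring B, the quaternary carbon that also bears CH3 and lies between the enol carbons C3–OH and C5–OH. In the aromatic precursor this atom is the hydrogen-free C-methyl carbon of ring B, so geranyl transfer to it by an aromatic prenyltransferase cannot end in rearomatisation. One operation forms the C–C bond, dearomatises ring B and sets the only stereocentre (R). The precursor is an achiral, unprotected methylene-bridged bis-acylphloroglucinol in which every ring carbon is substituted: ring A carries butanoyl and geranyl, ring B acetyl and methyl.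

Key step: step 8

Remark on the chemistry: the given structures are consistent and need no correction. C4 of ring B is R in the tautomer drawn, and keto–enol exchange in ring B does not touch it. Compound 3 is drawn as the free acid but made and used as its tris(ammonium) salt. Precursor 12 is left unprotected because the enzyme needs the ring B phenolate, and the aminomethyl handle is placed on the ring B half, which has a single free ring CH.

Step 1
Reactants: 1 geraniol
Product: 2 geranyl bromide [(2E)-1-bromo-3,7-dimethylocta-2,6-diene]
Conditions: PBr3 (0.4 equiv), Et2O, −10 °C, dark; used at once without distillation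
Reagents that add atoms: phosphorus tribromide, BrP(Br)Br
Why: Bromide displaces the primary allylic phosphite ester in an SN2 manner at low temperature, which should keep the E-alkene and avoid allylic transposition.

Step 2
Reactants: 2 geranyl bromide
Product: 3 geranyl diphosphate (isolated as the tris(ammonium) salt)
Conditions: (Bu4N)3HP2O7 (2 equiv), MeCN, rt; then sulfonic acid cation-exchange resin (NH4+ form), aq. NH4HCO3/iPrOH; cellulose chromatography; lyophilisation
Reagents that add atoms: tris(tetrabutylammonium) hydrogen diphosphate, CCCC[N+](CCCC)(CCCC)CCCC.CCCC[N+](CCCC)(CCCC)CCCC.CCCC[N+](CCCC)(CCCC)CCCC.OP(=O)([O-])OP(=O)([O-])[O-]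
Why: SN2 displacement of a primary allylic halide by the acetonitrile-soluble hydrogen diphosphate anion is the standard halide-to-diphosphate conversion for isoprenoid chains and should proceed without allylic shift; cation exchange then gives the water-soluble salt the enzyme accepts.

Step 3
Reactants: 4 phloroglucinol; 5 butyryl chloride
Product: 6 1-(2,4,6-trihydroxyphenyl)butan-1-one
Conditions: AlCl3 (3.5 equiv), PhNO2, rt → 65 °C; ice/2 M HCl
Reagents that add atoms: none
Why: Friedel–Crafts C-acylation (any O-acyl ester formed first undergoes Fries rearrangement under the same Lewis acid) should stop at the monoketone because the first acyl group deactivates the ring.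

Step 4
Reactants: 6 1-(2,4,6-trihydroxyphenyl)butan-1-one; 2 geranyl bromide
Product: 7 1-[3-[(2E)-3,7-dimethylocta-2,6-dien-1-yl]-2,4,6-trihydroxyphenyl]butan-1-one
Conditions: K2CO3 (1.1 equiv), acetone, reflux, N2; 6 in 1.5-fold excess, recovered on chromatography
Reagents that add atoms: none
Why: C-alkylation of the ambident phloroglucinolate (SN2 at the primary allylic bromide) takes place at one of the two equivalent unsubstituted ring carbons, as in known C-geranylations of acylphloroglucinols, and the excess of 6 should hold back a second alkylation.

Step 5
Reactants: 8 2-methylphloroglucinol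
Product: 9 1-(2,4,6-trihydroxy-3-methylphenyl)ethan-1-one
Conditions: AcCl (1.1 equiv), AlCl3 (3.5 equiv), PhNO2, rt → 60 °C; ice/2 M HCl
Reagents that add atoms: acetyl chloride, CC(Cl)=O
Why: Friedel–Crafts acylation at either of the two equivalent free ring positions of 8 should give a single monoketone, the acetyl group shutting off further acylation.

Step 6
Reactants: 9 1-(2,4,6-trihydroxy-3-methylphenyl)ethan-1-one
Product: 10 1-[3-[(dimethylamino)methyl]-2,4,6-trihydroxy-5-methylphenyl]ethan-1-one
Conditions: Me2NH (40% aq., 1.5 equiv), HCHO (37% aq., 1.05 equiv), EtOH, 0 °C → rt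
Reagents that add atoms: formaldehyde, C=O; dimethylamine, CNC
Why: In this Mannich reaction the iminium ion can only attack the one remaining ring CH of 9, and the excess amine should intercept formaldehyde before it can join two arenes.

Step 7
Reactants: 7 1-[3-[(2E)-3,7-dimethylocta-2,6-dien-1-yl]-2,4,6-trihydroxyphenyl]butan-1-one; 10 1-[3-[(dimethylamino)methyl]-2,4,6-trihydroxy-5-methylphenyl]ethan-1-one
Product: 12 1-[3-[(3-acetyl-2,4,6-trihydroxy-5-methylphenyl)methyl]-5-[(2E)-3,7-dimethylocta-2,6-dien-1-yl]-2,4,6-trihydroxyphenyl]butan-1-one (achiral bridged dimer), via ortho-quinone methide 11 (not isolated)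
Conditions: 1,4-dioxane, 90 °C, slow N2 stream; 7 (1.3 equiv)
Reagents that add atoms: none
Why: Thermal loss of dimethylamine from the ortho-hydroxybenzylamine gives ortho-quinone methide 11, which is captured in a conjugate addition by the only unsubstituted ring carbon of 7 (Mannich-base alkylation of a phenol); the neutral medium should spare the geranyl alkenes and the new bridge.

Step 8
Reactants: 12 achiral bridged dimer; 3 geranyl diphosphate
Product: 13 (4R)-2-acetyl-6-[[3-butanoyl-5-[(2E)-3,7-dimethylocta-2,6-dien-1-yl]-2,4,6-trihydroxyphenyl]methyl]-4-[(2E)-3,7-dimethylocta-2,6-dien-1-yl]-3,5-dihydroxy-4-methylcyclohexa-2,5-dien-1-one (CNP0209203.1)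
Conditions: evolved soluble aromatic prenyltransferase (ABBA fold, NphB-type scaffold; clarified lysate), MgCl2 (5 mM), Tris·HCl pH 7.5, DMSO (5% v/v), 30 °C, N2, dark; 3 (1.5 equiv) added in portions; EtOAc extraction, reversed-phase chromatography
Reagents that add atoms: none
Why: Proposed new method: the protein holds the diphosphate of 3 on a divalent magnesium ion and ionises the C1–O bond to an allyl cation–diphosphate pair, whose C1 is attacked by the ring B phenolate of 12 through its methyl-bearing carbon (para to the oxygen between the acetyl and bridge carbons); since that carbon has no hydrogen, the cyclohexadienyl cation is discharged by loss of an O–H proton and stays as the 3,5-dihydroxycyclohexa-2,5-dienone. The closest known reaction type is the geminal, dearomatising C-prenylation of acylphloroglucinols by aromatic prenyltransferases with dimethylallyl or geranyl diphosphate, which has not been shown on a methylene-bridged dimer. No ring is closed; a single C–C bond is formed. The quaternary centre is set by the protein alone: planar, achiral ring B is bound so that only one of its enantiotopic faces meets C1 of the cation, and the variant that delivers R is to be found by chiral HPLC screening of a prenyltransferase panel and sharpened by directed evolution. The step needs site selectivity (ring B C–CH3 over the geranyl-bearing carbon of ring A, the two bridge-bearing carbons and the oxygens) and a single transfer; the substrate helps because every ring carbon is substituted, so ordinary aromatic geranylation cannot compete, the methyl carbon is the least hindered ipso site, the product dienone is a weaker nucleophile than 12, and attack at C1 without allylic shift keeps the E-alkene.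

Compound list
1 | geraniol, (2E)-3,7-dimethylocta-2,6-dien-1-ol | CC(C)=CCC/C(C)=C/CO | starting material
2 | geranyl bromide, (2E)-1-bromo-3,7-dimethylocta-2,6-diene | CC(C)=CCC/C(C)=C/CBr | intermediate
3 | geranyl diphosphate (free acid drawn; handled as tris(ammonium) salt) | CC(C)=CCC/C(C)=C/COP(=O)(O)OP(=O)(O)O | intermediate
4 | phloroglucinol | Oc1cc(O)cc(O)c1 | starting material
5 | butyryl chloride | CCCC(Cl)=O | starting material
6 | 1-(2,4,6-trihydroxyphenyl)butan-1-one | CCCC(=O)c1c(O)cc(O)cc1O | intermediate
7 | 1-[3-[(2E)-3,7-dimethylocta-2,6-dien-1-yl]-2,4,6-trihydroxyphenyl]butan-1-one | CCCC(=O)c1c(O)cc(O)c(C/C=C(\C)CCC=C(C)C)c1O | intermediate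
8 | 2-methylphloroglucinol | Cc1c(O)cc(O)cc1O | starting material
9 | 1-(2,4,6-trihydroxy-3-methylphenyl)ethan-1-one | CC(=O)c1c(O)cc(O)c(C)c1O | intermediate
10 | 1-[3-[(dimethylamino)methyl]-2,4,6-trihydroxy-5-methylphenyl]ethan-1-one | CC(=O)c1c(O)c(CN(C)C)c(O)c(C)c1O | intermediate
11 | ortho-quinone methide, 4-acetyl-3,5-dihydroxy-2-methyl-6-methylidenecyclohexa-2,4-dien-1-one | C=C1C(=O)C(C)=C(O)C(C(C)=O)=C1O | intermediate (not isolated)
12 | achiral bridged dimer, 1-[3-[(3-acetyl-2,4,6-trihydroxy-5-methylphenyl)methyl]-5-[(2E)-3,7-dimethylocta-2,6-dien-1-yl]-2,4,6-trihydroxyphenyl]butan-1-one | CCCC(=O)c1c(O)c(C/C=C(\C)CCC=C(C)C)c(O)c(Cc2c(O)c(C)c(O)c(C(C)=O)c2O)c1O | intermediate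
13 | (4R)-2-acetyl-6-[[3-butanoyl-5-[(2E)-3,7-dimethylocta-2,6-dien-1-yl]-2,4,6-trihydroxyphenyl]methyl]-4-[(2E)-3,7-dimethylocta-2,6-dien-1-yl]-3,5-dihydroxy-4-methylcyclohexa-2,5-dien-1-one | CCCC(=O)c1c(O)c(C/C=C(\C)CCC=C(C)C)c(O)c(CC2=C(O)[C@@](C)(C/C=C(\C)CCC=C(C)C)C(O)=C(C(C)=O)C2=O)c1O | target

Total step count: 8. Longest linear sequence: 4 steps (steps 3, 4, 7, 8 from phloroglucinol; the branches from geraniol and from 2-methylphloroglucinol are equally long).

Steps most likely to fail

Step 8. The bulky dimer may bind poorly or in the wrong register, so that transfer is slow, goes to a phenolic oxygen or a ring A carbon, shows weak facial bias, or is followed by a second transfer. The fallback sets out from 12 and uses the bromide 2 in place of the diphosphate. Classical phenolate alkylation (NaOMe, MeOH, −10 °C), the known way to geminal dearomatising allylation of fully substituted acylphloroglucinols, should place geranyl on the least hindered ipso carbon, the ring B methyl carbon. After removal of isomeric alkylation products on silica this would give the racemic geranylated dienone F1. Preparative HPLC on a chiral stationary phase (amylose tris(3,5-dimethylphenylcarbamate)) would then separate the enantiomers, and the R enantiomer rejoins the route at 13.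

Step 7. The quinone methide may attack an already substituted ring carbon of 10 or of the product, which exchanges aryl halves across the bridge and leads to symmetrical dimers, or it may oligomerise. The fallback sets out from 7 and reverses the roles of the two halves. A Mannich reaction at its single free ring carbon (Me2NH, HCHO, EtOH, 0 °C → rt) would give the ring A Mannich base F2. Heating F2 in 1,4-dioxane with an excess of the small, cheap arene 9 would release the ring A ortho-quinone methide F3, which 9 traps through its only free ring carbon. The sequence comes back to the route at 12.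

Step 4. The ambident phenolate may be alkylated on oxygen or twice on carbon, including geminal alkylation with loss of aromaticity. The fallback sets out from 6 and takes geraniol 1 directly as the electrophile under acid catalysis (BF3·OEt2, substoichiometric, 1,4-dioxane, rt). This is a Friedel–Crafts allylation in which no phenolate is present, so oxygen and geminal alkylation fall away; short reaction times guard against cyclisation of the side chain onto an ortho hydroxyl. It comes back to the route at 7 and makes no new compound (F0).

Further compounds
F1 | step 8 | racemic 2-acetyl-6-[[3-butanoyl-5-[(2E)-3,7-dimethylocta-2,6-dien-1-yl]-2,4,6-trihydroxyphenyl]methyl]-4-[(2E)-3,7-dimethylocta-2,6-dien-1-yl]-3,5-dihydroxy-4-methylcyclohexa-2,5-dien-1-one | CCCC(=O)c1c(O)c(C/C=C(\C)CCC=C(C)C)c(O)c(CC2=C(O)C(C)(C/C=C(\C)CCC=C(C)C)C(O)=C(C(C)=O)C2=O)c1O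
F2 | step 7 | 1-[3-[(dimethylamino)methyl]-5-[(2E)-3,7-dimethylocta-2,6-dien-1-yl]-2,4,6-trihydroxyphenyl]butan-1-one | CCCC(=O)c1c(O)c(CN(C)C)c(O)c(C/C=C(\C)CCC=C(C)C)c1O
F3 | step 7 | 4-butanoyl-2-[(2E)-3,7-dimethylocta-2,6-dien-1-yl]-3,5-dihydroxy-6-methylidenecyclohexa-2,4-dien-1-one | C=C1C(=O)C(C/C=C(\C)CCC=C(C)C)=C(O)C(C(=O)CCC)=C1O
F0 | step 4 | none | none
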